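**Retrosynthetic overview**
- Triene: the C2'–C3' bond is cut by hydrostannation/Stille coupling between a C4-ethynyl epoxyquinol enamide and a bromodienamide that already carries the five-membered aminoenol ring (bought, never built).
- Enamide C2–N bond: copper-catalysed amidation of a 2-iodoenone with the side-chain primary amide (asymmetric allylic methylation, ozonolysis, Wittig).
- Stereotriad and oxirane ring: one hydroxyl-directed, tartrate-mediated desymmetrising epoxidation of an achiral alkynyl p-quinol.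
- Key step: the quaternary C4–O bond is made by radical-chain ipso-hydroxylation (dearomatisation) of 4-[(trimethylsilyl)ethynyl]phenol, so oxygen is delivered to the ring carbon that already bears the chain.
- Ring order: arene ring of 4-iodophenol → cyclohexadienone (radical step) → oxirane (epoxidation); the cyclopentenone ring arrives intact in the last step.

Assumption: (E)-1-bromohept-2-ene, glutaconaldehyde potassium salt and 2-amino-3-hydroxycyclopent-2-en-1-one are taken as catalogue compounds.

**Route**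

Step 1
Reactants: 1 (E)-1-bromohept-2-ene
Product: 2 (R)-3-methylhept-1-ene
Conditions: MeMgBr (1.2 equiv), CuBr·SMe2 (1 mol%), (R,R)-Taniaphos (1.1 mol%), CH2Cl2, −75 °C
Reagents that add atoms: methylmagnesium bromide, C[Mg]Br
Why: Copper-catalysed asymmetric allylic alkylation (SN2′) of an (E)-allylic bromide with MeMgBr, in which the Cu–Taniaphos complex delivers methyl to one face of C3 and so sets the R centre (the ligand hand written is taken to give R and must be confirmed by rotation; its antipode gives S).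

Step 2
Reactants: 2 (R)-3-methylhept-1-ene
Product: 3 (R)-2-methylhexanal
Conditions: O3, CH2Cl2, −78 °C; then Me2S, −78 °C → rt
Reagents that add atoms: ozone, [O-][O+]=O
Why: Ozonolysis with reductive work-up cleaves the vinyl group to the aldehyde without touching the neighbouring stereocentre, which survives because the aldehyde is kept cold, base-free and used at once.

Step 3
Reactants: 3 (R)-2-methylhexanal; 4 2-bromopropanamide
Product: 7 (2E,4R)-2,4-dimethyloct-2-enamide, via phosphonium bromide 5 (not isolated), via amide ylide 6 (not isolated)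
Conditions: PPh3, toluene, 90 °C; KOtBu, THF, 0 °C; then 3, 0 °C → rt
Reagents that add atoms: none
Why: One-pot Wittig olefination in which the amide-stabilised ylide gives the trisubstituted E-alkene and is too weakly basic to enolise the α-stereocentre of the aldehyde.

Step 4
Reactants: 8 glutaconaldehyde potassium salt
Product: 9 (2E,4E)-5-bromopenta-2,4-dienal
Conditions: Ph3PBr2, CH2Cl2, 0 °C → rt
Reagents that add atoms: dibromotriphenylphosphorane, BrP(Br)(c1ccccc1)(c1ccccc1)c1ccccc1
Why: Deoxybromination of a vinylogous carboxylate (the enolate oxygen is activated as an oxyphosphonium and replaced by bromide through addition–elimination) gives the thermodynamically preferred E,E-bromodienal.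

Step 5
Reactants: 9 (2E,4E)-5-bromopenta-2,4-dienal
Product: 10 (2E,4E)-5-bromopenta-2,4-dienoic acid
Conditions: NaClO2, NaH2PO4, 2-methylbut-2-ene, tBuOH/H2O, 0 °C → rt
Reagents that add atoms: sodium chlorite, [Na+].[O-]Cl=O
Why: Pinnick oxidation converts the enal to the acid under buffered conditions that leave the bromodiene intact, with 2-methylbut-2-ene scavenging the hypochlorous acid.

Step 6
Reactants: 10 (2E,4E)-5-bromopenta-2,4-dienoic acid; 11 2-amino-3-hydroxycyclopent-2-en-1-one
Product: 13 (2E,4E)-5-bromo-N-(2-hydroxy-5-oxocyclopent-1-en-1-yl)penta-2,4-dienamide, via acid chloride 12 (not isolated)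
Conditions: (COCl)2, DMF (cat.), CH2Cl2, 0 °C → rt; then 11, Et3N, CH2Cl2/DMF, 0 °C → rt
Reagents that add atoms: none
Why: Acid chloride formation followed by N-acylation of the aminoenol (any O-acyl isomer shifts to nitrogen under Et3N) gives the amide, and no stereocentre is involved.

Step 7
Reactants: 14 4-iodophenol; 15 ethynyltrimethylsilane
Product: 16 4-[(trimethylsilyl)ethynyl]phenol
Conditions: Pd(PPh3)2Cl2 (2 mol%), CuI (4 mol%), Et3N, THF, rt
Reagents that add atoms: none
Why: Sonogashira coupling of an aryl iodide is fast at room temperature and tolerates the free phenol.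

Step 8
Reactants: 16 4-[(trimethylsilyl)ethynyl]phenol
Product: 17 4-hydroxy-4-[(trimethylsilyl)ethynyl]cyclohexa-2,5-dien-1-one
Conditions: mCPBA (1.2 equiv), (BzO)2 (10 mol%), CH2Cl2, visible light, 40 °C
Reagents that add atoms: 3-chloroperbenzoic acid, OOC(=O)c1cccc(Cl)c1
Why: Radical-initiated peracid para-hydroxylation of a 4-substituted phenol (dearomatisation), in which benzoyloxyl radicals start a chain and the phenoxyl radical, reacting through its C4-centred form, takes OH from the peracid O–O bond by homolytic substitution while the silylalkyne shields the side chain; the product is achiral.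

Step 9
Reactants: 17 4-hydroxy-4-[(trimethylsilyl)ethynyl]cyclohexa-2,5-dien-1-one
Product: 18 (1S,5R,6R)-5-hydroxy-5-[(trimethylsilyl)ethynyl]-7-oxabicyclo[4.1.0]hept-3-en-2-one
Conditions: Ph3COOH (1.05 equiv), NaN(SiMe3)2, diisopropyl tartrate of the handedness that delivers 18, toluene, −78 → −45 °C; aq. NH4Cl
Reagents that add atoms: trityl hydroperoxide, OOC(c1ccccc1)(c1ccccc1)c1ccccc1
Why: Proposed new method: the hydroxyl-directed, tartrate-mediated nucleophilic (Weitz–Scheffer) epoxidation known for hydroxy-bearing quinone monoketals is applied to a p-quinol, the sodium alkoxide at the carbinol carbon binding the tartrate–trityl peroxide aggregate so that peroxide adds to one of the two enantiotopic enone β-carbons on the hydroxyl face, which fixes all three ring stereocentres at once with the epoxide syn to OH (the tartrate hand must be confirmed on the first run).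

Step 10
Reactants: 18 (1S,5R,6R)-5-hydroxy-5-[(trimethylsilyl)ethynyl]-7-oxabicyclo[4.1.0]hept-3-en-2-one
Product: 19 (1S,5R,6R)-5-hydroxy-3-iodo-5-[(trimethylsilyl)ethynyl]-7-oxabicyclo[4.1.0]hept-3-en-2-one
Conditions: I2, pyridine, CH2Cl2, 0 °C → rt
Reagents that add atoms: iodine, II
Why: Johnson α-iodination (pyridine conjugate addition, iodination of the enolate, elimination) works on γ,γ-disubstituted and epoxide-bearing cyclohexenones and leaves the stereocentres untouched.

Step 11
Reactants: 19 (1S,5R,6R)-5-hydroxy-3-iodo-5-[(trimethylsilyl)ethynyl]-7-oxabicyclo[4.1.0]hept-3-en-2-one; 7 (2E,4R)-2,4-dimethyloct-2-enamide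
Product: 20 (2E,4R)-N-{(1S,5R,6R)-5-hydroxy-2-oxo-5-[(trimethylsilyl)ethynyl]-7-oxabicyclo[4.1.0]hept-3-en-3-yl}-2,4-dimethyloct-2-enamide
Conditions: 7 (1.2 equiv), CuI (10 mol%), trans-N,N'-dimethylcyclohexane-1,2-diamine (20 mol%), K2CO3, toluene, 50 °C
Reagents that add atoms: none
Why: Goldberg–Buchwald copper-catalysed vinylic amidation couples the activated 2-iodoenone with the primary amide under mild carbonate conditions, and the syn hydroxy-epoxide cannot undergo Payne rearrangement, so no stereocentre is disturbed.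

Step 12
Reactants: 20 (2E,4R)-N-{(1S,5R,6R)-5-hydroxy-2-oxo-5-[(trimethylsilyl)ethynyl]-7-oxabicyclo[4.1.0]hept-3-en-3-yl}-2,4-dimethyloct-2-enamide
Product: 21 (2E,4R)-N-[(1S,5R,6R)-5-ethynyl-5-hydroxy-2-oxo-7-oxabicyclo[4.1.0]hept-3-en-3-yl]-2,4-dimethyloct-2-enamide
Conditions: Bu4NF, AcOH, THF, 0 °C
Reagents that add atoms: none
Why: Fluoride-induced protodesilylation cleaves the C(sp)–Si bond selectively, and acetic acid buffering protects the base-sensitive epoxy enone.

Step 13
Reactants: 21 (2E,4R)-N-[(1S,5R,6R)-5-ethynyl-5-hydroxy-2-oxo-7-oxabicyclo[4.1.0]hept-3-en-3-yl]-2,4-dimethyloct-2-enamide; 13 (2E,4E)-5-bromo-N-(2-hydroxy-5-oxocyclopent-1-en-1-yl)penta-2,4-dienamide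
Product: 23 (2E,4R)-N-[(1S,5S,6R)-5-hydroxy-5-[(1E,3E,5E)-7-[(2-hydroxy-5-oxocyclopent-1-en-1-yl)amino]-7-oxohepta-1,3,5-trien-1-yl]-2-oxo-7-oxabicyclo[4.1.0]hept-3-en-3-yl]-2,4-dimethyloct-2-enamide, via vinylstannane 22 (not isolated)
Conditions: Bu3SnH (1.05 equiv, slow addition), Pd(PPh3)2Cl2 (3 mol%), THF, 0 °C; then 13, Pd(MeCN)2Cl2 (5 mol%), DMF, rt, dark
Reagents that add atoms: none
Why: Palladium-catalysed syn-hydrostannation of the terminal alkyne of a tertiary propargylic alcohol places tin on the distal carbon with E geometry, and the Stille coupling with the bromodiene proceeds with retention at both partners to give the E,E,E-triene without touching any stereocentre.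

**Compound list**

1 | (E)-1-bromohept-2-ene | CCCC/C=C/CBr | starting material
2 | (R)-3-methylhept-1-ene | CCCC[C@@H](C)C=C | intermediate
3 | (R)-2-methylhexanal | CCCC[C@@H](C)C=O | intermediate
4 | 2-bromopropanamide (racemic) | CC(Br)C(N)=O | starting material
5 | (1-amino-1-oxopropan-2-yl)triphenylphosphonium bromide | CC(C(N)=O)[P+](c1ccccc1)(c1ccccc1)c1ccccc1.[Br-] | intermediate
6 | 2-(triphenyl-λ5-phosphanylidene)propanamide | CC(C(N)=O)=P(c1ccccc1)(c1ccccc1)c1ccccc1 | intermediate
7 | (2E,4R)-2,4-dimethyloct-2-enamide | CCCC[C@@H](C)/C=C(\C)C(N)=O | intermediate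
8 | glutaconaldehyde potassium salt, potassium (1E,3E)-5-oxopenta-1,3-dien-1-olate | [K+].[O-]/C=C/C=C/C=O | starting material
9 | (2E,4E)-5-bromopenta-2,4-dienal | O=C/C=C/C=C/Br | intermediate
10 | (2E,4E)-5-bromopenta-2,4-dienoic acid | OC(=O)/C=C/C=C/Br | intermediate
11 | 2-amino-3-hydroxycyclopent-2-en-1-one | NC1=C(O)CCC1=O | starting material
12 | (2E,4E)-5-bromopenta-2,4-dienoyl chloride | O=C(Cl)/C=C/C=C/Br | intermediate
13 | (2E,4E)-5-bromo-N-(2-hydroxy-5-oxocyclopent-1-en-1-yl)penta-2,4-dienamide | O=C(/C=C/C=C/Br)NC1=C(O)CCC1=O | intermediate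
14 | 4-iodophenol | Oc1ccc(I)cc1 | starting material
15 | ethynyltrimethylsilane | C#C[Si](C)(C)C | starting material
16 | 4-[(trimethylsilyl)ethynyl]phenol | Oc1ccc(cc1)C#C[Si](C)(C)C | intermediate
17 | 4-hydroxy-4-[(trimethylsilyl)ethynyl]cyclohexa-2,5-dien-1-one (achiral) | O=C1C=CC(O)(C#C[Si](C)(C)C)C=C1 | intermediate
18 | (1S,5R,6R)-5-hydroxy-5-[(trimethylsilyl)ethynyl]-7-oxabicyclo[4.1.0]hept-3-en-2-one (epoxide syn to OH) | C1=C[C@@](O)(C#C[Si](C)(C)C)[C@@H]2O[C@@H]2C1=O | intermediate
19 | (1S,5R,6R)-5-hydroxy-3-iodo-5-[(trimethylsilyl)ethynyl]-7-oxabicyclo[4.1.0]hept-3-en-2-one | IC1=C[C@@](O)(C#C[Si](C)(C)C)[C@@H]2O[C@@H]2C1=O | intermediate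
20 | (2E,4R)-N-{(1S,5R,6R)-5-hydroxy-2-oxo-5-[(trimethylsilyl)ethynyl]-7-oxabicyclo[4.1.0]hept-3-en-3-yl}-2,4-dimethyloct-2-enamide | CCCC[C@@H](C)/C=C(\C)C(=O)NC1=C[C@@](O)(C#C[Si](C)(C)C)[C@@H]2O[C@@H]2C1=O | intermediate
21 | (2E,4R)-N-[(1S,5R,6R)-5-ethynyl-5-hydroxy-2-oxo-7-oxabicyclo[4.1.0]hept-3-en-3-yl]-2,4-dimethyloct-2-enamide | CCCC[C@@H](C)/C=C(\C)C(=O)NC1=C[C@@](O)(C#C)[C@@H]2O[C@@H]2C1=O | intermediate
22 | (2E,4R)-N-{(1S,5R,6R)-5-hydroxy-2-oxo-5-[(E)-2-(tributylstannyl)ethenyl]-7-oxabicyclo[4.1.0]hept-3-en-3-yl}-2,4-dimethyloct-2-enamide | CCCC[C@@H](C)/C=C(\C)C(=O)NC1=C[C@@](O)(/C=C/[Sn](CCCC)(CCCC)CCCC)[C@@H]2O[C@@H]2C1=O | intermediate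
23 | (2E,4R)-N-[(1S,5S,6R)-5-hydroxy-5-[(1E,3E,5E)-7-[(2-hydroxy-5-oxocyclopent-1-en-1-yl)amino]-7-oxohepta-1,3,5-trien-1-yl]-2-oxo-7-oxabicyclo[4.1.0]hept-3-en-3-yl]-2,4-dimethyloct-2-enamide | CCCC[C@@H](C)/C=C(\C)C(=O)NC1=C[C@@](O)(/C=C/C=C/C=C/C(=O)NC2=C(O)CCC2=O)[C@@H]2O[C@@H]2C1=O | target

**Step count**
Total: 13 steps. Longest linear sequence: 7 steps (14 → 23, steps 7 to 13).

**Steps most likely to fail**

Step 9 (desymmetrising epoxidation; enantioselectivity and syn delivery are unproven on a p-quinol). The fallback sets out from 17 and comes back at 18. It replaces alkoxide-directed metal-peroxide delivery by iminium-ion organocatalysis: 9-amino-9-deoxy-epi-quinine bis(trifluoroacetate) (10 mol%), 50% aq. H2O2, dioxane, 30 °C. The chiral primary amine condenses with the dienone carbonyl, its protonated quinuclidine steers hydrogen peroxide to one enantiotopic β-carbon, and hydrogen bonding to the free hydroxyl favours the syn face. No new compound lies on this path, which is why its entry below is F0.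

Step 8 (radical ipso-hydroxylation; phenoxyl dimerisation through the free ortho positions and over-oxidation of 17 to a racemic epoxide compete, and an alkynylphenol is an untested substrate). The fallback sets out from 16 and comes back at 17. It replaces the peracid chain by metal–superoxo radical coupling: Co(salen), that is [N,N'-ethylenebis(salicylideneiminato)]cobalt with divalent cobalt (10 mol%), O2 (1 atm), MeOH/CH2Cl2, rt. The cobalt-bound superoxo radical couples with the phenoxyl radical at the para carbon to give 4-hydroperoxy-4-[(trimethylsilyl)ethynyl]cyclohexa-2,5-dien-1-one F1, which Me2S reduces in the same flask to 17.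

Step 13 (one-pot hydrostannation/Stille on the fully functionalised epoxy enone; regiochemistry of tin addition, over-reduction by tin hydride and protodestannylation are the dangers). The fallback sets out from 21 and comes back at 23. Hydrostannation alone (Bu3SnH, Pd(PPh3)2Cl2, THF, 0 °C) gives 22, which is treated with I2 (CH2Cl2, 0 °C) to give (2E,4R)-N-{(1S,5R,6R)-5-hydroxy-5-[(E)-2-iodoethenyl]-2-oxo-7-oxabicyclo[4.1.0]hept-3-en-3-yl}-2,4-dimethyloct-2-enamide F2. Separately, (E)-penta-2,4-dienoic acid is coupled with 11 (N-ethyl-N'-(3-dimethylaminopropyl)carbodiimide hydrochloride, Et3N, DMF) to give (2E)-N-(2-hydroxy-5-oxocyclopent-1-en-1-yl)penta-2,4-dienamide F3. A ligand-free Heck reaction of F2 with F3 (Pd(OAc)2, Bu4NCl, NaHCO3, DMF, rt) then forms the C2'–C3' bond at the terminal carbon of the diene and gives 23.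

**Further compounds**

F1 | step 8 | 4-hydroperoxy-4-[(trimethylsilyl)ethynyl]cyclohexa-2,5-dien-1-one | O=C1C=CC(OO)(C#C[Si](C)(C)C)C=C1
F0 | step 9 | none | none
F2 | step 13 | (2E,4R)-N-{(1S,5R,6R)-5-hydroxy-5-[(E)-2-iodoethenyl]-2-oxo-7-oxabicyclo[4.1.0]hept-3-en-3-yl}-2,4-dimethyloct-2-enamide | CCCC[C@@H](C)/C=C(\C)C(=O)NC1=C[C@@](O)(/C=C/I)[C@@H]2O[C@@H]2C1=O
F3 | step 13 | (2E)-N-(2-hydroxy-5-oxocyclopent-1-en-1-yl)penta-2,4-dienamide | C=C/C=C/C(=O)NC1=C(O)CCC1=O
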